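**Retrosynthetic overview**
1. The C4–O–C4 ether is made last: acid-catalysed SN1 etherification of two molecules of (2R,3R,4R)-teracacidin. The nucleophilic half keeps 4R; the cationic half is captured on its β-face and becomes 4S.
2. Both teracacidin molecules come from one para-xylylene-bridged bis(flavan-4-ol) by hydrogenolysis. That compound comes from a two-fold enantioselective cis-hydrogenation and hydride reduction of a bridged bis(3-benzyloxyflavone).
3. Key disconnection: the bridged bis-flavonol comes from a bridged dialdehyde and two 2-hydroxyacetophenones by a two-directional Claisen–Schmidt/Algar–Flynn–Oyamada sequence in one pot.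
4. Ring order: rings A and B are bought (gallacetophenone, 4-hydroxybenzaldehyde). The two C rings close together in step 3 and are reduced in step 5. No other ring is formed.

Assumption: the ruthenium catalyst made from (R,R)-SINpEt·HBF4 (1,3-bis[(R)-1-(1-naphthyl)ethyl]imidazolinium tetrafluoroborate) adds H2 to the face that gives the 2R series; if it proves to be the other face, the (S,S)-salt is used instead.

**Step 1**
Reactants: 1 gallacetophenone (1-(2,3,4-trihydroxyphenyl)ethan-1-one); 2 benzyl bromide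
Product: 3 gallacetophenone 3,4-dibenzyl ether (1-[3,4-bis(benzyloxy)-2-hydroxyphenyl]ethan-1-one)
Conditions: BnBr (2.1 equiv), K2CO3 (2.2 equiv), acetone, reflux
Reagents that add atoms: benzyl bromide, BrCc1ccccc1
Why: Williamson etherification; the 2-OH is held in a hydrogen bond to the acetyl C=O and stays free while the 3- and 4-OH are benzylated; no stereocenter.

**Step 2**
Reactants: 4 para-hydroxybenzaldehyde (4-hydroxybenzaldehyde, two molecules); 5 para-xylylene dibromide (1,4-bis(bromomethyl)benzene)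
Product: 6 bridged dialdehyde (4,4'-[1,4-phenylenebis(methyleneoxy)]dibenzaldehyde)
Conditions: K2CO3, DMF, 60 °C
Reagents that add atoms: 1,4-bis(bromomethyl)benzene, BrCc1ccc(CBr)cc1
Why: double Williamson etherification with a benzylic dibromide; the para-xylylene unit is a two-armed benzyl-type protecting group that joins the two ring B precursors and leaves later by hydrogenolysis; no stereocenter.

**Step 3 (key step)**
Reactants: 3 gallacetophenone 3,4-dibenzyl ether (two molecules); 6 bridged dialdehyde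
Product: 8 bridged bis-flavonol (1,4-bis({4-[7,8-bis(benzyloxy)-3-hydroxy-4-oxo-4H-chromen-2-yl]phenoxy}methyl)benzene), via bis-chalcone 7 (not isolated)
Conditions: KOH, EtOH–THF, rt; then NaOH, 30% H2O2, 0 °C to rt; then dilute HCl
Reagents that add atoms: hydrogen peroxide, OO
Why: two-directional Claisen–Schmidt (aldol) condensation gives the (E,E)-bis-chalcone and the Algar–Flynn–Oyamada reaction then runs on both arms in the same pot (HOO− epoxidises each enone, the 2'-phenoxide opens the epoxide 6-endo at the benzylic carbon, the dihydroflavonol is oxidised on to the flavonol), so both ring C pyranones close in one operation, the free 6'-position favouring flavonol over aurone; no stereocenter is formed.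

**Step 4**
Reactants: 8 bridged bis-flavonol; 2 benzyl bromide (two molecules)
Product: 9 bridged bis(3-benzyloxyflavone) (1,4-bis({4-[3,7,8-tris(benzyloxy)-4-oxo-4H-chromen-2-yl]phenoxy}methyl)benzene)
Conditions: BnBr, K2CO3, DMF, 50 °C
Reagents that add atoms: benzyl bromide, BrCc1ccccc1
Why: Williamson O-benzylation of the acidic enolic 3-OH, which masks the chelating 3-hydroxy-4-keto unit (it would bind the ruthenium catalyst of step 5) with a group that leaves in the later hydrogenolysis; no stereocenter.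

**Step 5**
Reactants: 9 bridged bis(3-benzyloxyflavone)
Product: 11 bridged bis(flavan-4-ol) (1,4-bis({4-[(2R,3R,4R)-3,7,8-tris(benzyloxy)-4-hydroxy-3,4-dihydro-2H-chromen-2-yl]phenoxy}methyl)benzene), via bis-flavanone 10 (not isolated)
Conditions: H2 (100 bar), [Ru(cod)(2-methylallyl)2] (5 mol %), (R,R)-SINpEt·HBF4 (10 mol %), KOtBu (12 mol %), toluene, 40 °C; then NaBH4, THF–MeOH, −20 °C
Reagents that add atoms: none
Why: Proposed new method: the chiral ruthenium–N-heterocyclic-carbene hydride adds H2 syn across the C2=C3 enol-ether bond of each pyranone from one face, so 2-aryl and 3-OBn end up cis and catalyst control sets 2R,3S in ketone 10 (closest known reaction type: Ru–carbene-catalysed asymmetric hydrogenation of flavones and chromones to flavanones and cis-flavanols); NaBH4 then attacks each C4=O axially, anti to the axial 3-OBn, which gives the all-cis 4R alcohol by substrate control.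

**Step 6**
Reactants: 11 bridged bis(flavan-4-ol)
Product: 12 teracacidin ((2R,3R,4R)-2-(4-hydroxyphenyl)-3,4-dihydro-2H-chromene-3,4,7,8-tetrol, two molecules)
Conditions: H2 (1 atm), Pd(OH)2/C, EtOAc–THF, solid NaHCO3, rt
Reagents that add atoms: none
Why: palladium-catalysed hydrogenolysis cleaves all eight benzylic C–O bonds of the benzyl-type ethers (six benzyl groups and both arms of the bridge) faster than the C4 benzylic alcohol under acid-free conditions and releases two molecules of the free pentol; no stereocenter is touched.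

**Step 7**
Reactants: 12 teracacidin (two molecules)
Product: 13 target ((2R,3R,4R)-4-{[(2R,3R,4S)-3,7,8-trihydroxy-2-(4-hydroxyphenyl)-3,4-dihydro-2H-chromen-4-yl]oxy}-2-(4-hydroxyphenyl)-3,4-dihydro-2H-chromene-3,7,8-triol)
Conditions: camphorsulfonic acid (5 mol %), 3 Å molecular sieves, THF (0.5 M), 0 °C to rt; Et3N quench; Sephadex LH-20
Reagents that add atoms: none
Why: Brønsted-acid-catalysed SN1 etherification (the way flavan-3,4-diols form 4-O-ethers): ionisation of the 4-OH, helped by the para 7-OH of ring A, gives a quinone-methide-type C4 cation that is captured by the equatorial 4-OH of a second, un-ionised molecule (which keeps 4R) by axial attack on the β-face, anti to the axial 3-OH and the 2-aryl group, setting 4S in the electrophilic half.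

**Compound list**
1 | gallacetophenone, 1-(2,3,4-trihydroxyphenyl)ethan-1-one | CC(=O)c1ccc(O)c(O)c1O | starting material
2 | benzyl bromide | BrCc1ccccc1 | starting material
3 | 1-[3,4-bis(benzyloxy)-2-hydroxyphenyl]ethan-1-one | CC(=O)c1ccc(OCc2ccccc2)c(OCc2ccccc2)c1O | intermediate
4 | 4-hydroxybenzaldehyde | O=Cc1ccc(O)cc1 | starting material
5 | 1,4-bis(bromomethyl)benzene | BrCc1ccc(CBr)cc1 | starting material
6 | 4,4'-[1,4-phenylenebis(methyleneoxy)]dibenzaldehyde | O=Cc1ccc(OCc2ccc(COc3ccc(C=O)cc3)cc2)cc1 | intermediate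
7 | (2E,2'E)-3,3'-[1,4-phenylenebis(methyleneoxy-4,1-phenylene)]bis{1-[3,4-bis(benzyloxy)-2-hydroxyphenyl]prop-2-en-1-one} (bis-chalcone) | Oc1c(C(=O)/C=C/c2ccc(OCc3ccc(COc4ccc(/C=C/C(=O)c5ccc(OCc6ccccc6)c(OCc6ccccc6)c5O)cc4)cc3)cc2)ccc(OCc2ccccc2)c1OCc1ccccc1 | intermediate (not isolated)
8 | 1,4-bis({4-[7,8-bis(benzyloxy)-3-hydroxy-4-oxo-4H-chromen-2-yl]phenoxy}methyl)benzene (bridged bis-flavonol) | O=c1c(O)c(-c2ccc(OCc3ccc(COc4ccc(-c5oc6c(ccc(OCc7ccccc7)c6OCc6ccccc6)c(=O)c5O)cc4)cc3)cc2)oc2c1ccc(OCc1ccccc1)c2OCc1ccccc1 | intermediate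
9 | 1,4-bis({4-[3,7,8-tris(benzyloxy)-4-oxo-4H-chromen-2-yl]phenoxy}methyl)benzene | O=c1c(OCc2ccccc2)c(-c2ccc(OCc3ccc(COc4ccc(-c5oc6c(ccc(OCc7ccccc7)c6OCc6ccccc6)c(=O)c5OCc5ccccc5)cc4)cc3)cc2)oc2c1ccc(OCc1ccccc1)c2OCc1ccccc1 | intermediate
10 | 1,4-bis({4-[(2R,3S)-3,7,8-tris(benzyloxy)-4-oxo-3,4-dihydro-2H-chromen-2-yl]phenoxy}methyl)benzene (2,3-cis in both halves) | c1cc(COc2ccc(cc2)[C@H]2Oc3c(ccc(OCc4ccccc4)c3OCc3ccccc3)C(=O)[C@H]2OCc2ccccc2)ccc1COc1ccc(cc1)[C@H]1Oc2c(ccc(OCc3ccccc3)c2OCc2ccccc2)C(=O)[C@H]1OCc1ccccc1 | intermediate (not isolated)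
11 | 1,4-bis({4-[(2R,3R,4R)-3,7,8-tris(benzyloxy)-4-hydroxy-3,4-dihydro-2H-chromen-2-yl]phenoxy}methyl)benzene (all-cis in both halves) | c1cc(COc2ccc(cc2)[C@H]2Oc3c(ccc(OCc4ccccc4)c3OCc3ccccc3)[C@@H](O)[C@H]2OCc2ccccc2)ccc1COc1ccc(cc1)[C@H]1Oc2c(ccc(OCc3ccccc3)c2OCc2ccccc2)[C@@H](O)[C@H]1OCc1ccccc1 | intermediate
12 | teracacidin, (2R,3R,4R)-2-(4-hydroxyphenyl)-3,4-dihydro-2H-chromene-3,4,7,8-tetrol (2,3-cis-3,4-cis) | Oc1ccc([C@H]2Oc3c(ccc(O)c3O)[C@@H](O)[C@H]2O)cc1 | intermediate
13 | (2R,3R,4R)-4-{[(2R,3R,4S)-3,7,8-trihydroxy-2-(4-hydroxyphenyl)-3,4-dihydro-2H-chromen-4-yl]oxy}-2-(4-hydroxyphenyl)-3,4-dihydro-2H-chromene-3,7,8-triol | Oc1ccc([C@H]2Oc3c(ccc(O)c3O)[C@@H](O[C@H]3c4ccc(O)c(O)c4O[C@H](c4ccc(O)cc4)[C@@H]3O)[C@H]2O)cc1 | target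

**Step count and risks**
Total steps: 7. Longest linear sequence: 6 (steps 1, 3, 4, 5, 6, 7, or 2, 3, 4, 5, 6, 7).

The three steps most likely to fail:

Step 5 (new asymmetric hydrogenation of a tetrasubstituted 3-alkoxyflavone, twice in one molecule). Conversion or ee may be poor. Fallback: give up asymmetric catalysis and resolve. Starting from 8, hydrogenolysis (H2, Pd/C, THF–MeOH) frees 3,7,8,4'-tetrahydroxyflavone F1 (two molecules per 8). Hydrogenation of F1 over Raney Ni (H2 50 bar, EtOH, 60 °C) is the classical all-cis reduction of a flavonol and gives the diol as the racemate, that is 12 together with ent-teracacidin F2. Preparative chromatography on a chiral stationary phase separates them, and the route is rejoined at 12 (steps 4 to 6 are skipped).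

Step 6 (hydrogenolysis in the presence of the electron-rich benzylic 4-OH). Over-reduction at C4 to the flavan-3-ol is possible. Fallback: change the protecting groups so that no hydrogenolysis follows the reduction. Starting from 8, H2 and Pd/C at the flavonol stage give tetrahydroxyflavone F1. TBSCl and imidazole in DMF give the tetrakis(tert-butyldimethylsilyl) ether F3. The hydrogenation and NaBH4 sequence of step 5 then gives the silylated all-cis flavan-4-ol F4. Bu4NF buffered with AcOH in THF at 0 °C removes the silyl groups, and the route is rejoined at 12.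

Step 7 (self-condensation). The 3-OH or ring carbons of a second molecule can also trap the cation. The product can ionise again and drift to the 4β,4β-ether. Oligomers can form. The reaction is therefore stopped at partial conversion and 12 is recycled. Because the product is a homochiral dimer, the minor enantiomer of 12 ends up mostly in separable diastereomers. Fallback: separate the electrophile and nucleophile roles. Starting from 12, thiolysis with benzyl mercaptan (AcOH, rt) gives the 4β-benzylsulfanyl flavan-3-ol F5. AgBF4 with 2,6-di-tert-butyl-4-methylpyridine in THF at −15 °C ionises only the C–S bond of F5, and an excess of 12 traps the cation with its 4-OH on the β-face. The route is rejoined at 13.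

**Further compounds**
F1 | step 5 | 3,7,8-trihydroxy-2-(4-hydroxyphenyl)-4H-chromen-4-one (3,7,8,4'-tetrahydroxyflavone) | O=c1c(O)c(-c2ccc(O)cc2)oc2c(O)c(O)ccc12
F2 | step 5 | ent-teracacidin, (2S,3S,4S)-2-(4-hydroxyphenyl)-3,4-dihydro-2H-chromene-3,4,7,8-tetrol | Oc1ccc([C@@H]2Oc3c(ccc(O)c3O)[C@H](O)[C@@H]2O)cc1
F3 | step 6 | 3,7,8-tris[(tert-butyldimethylsilyl)oxy]-2-{4-[(tert-butyldimethylsilyl)oxy]phenyl}-4H-chromen-4-one | CC(C)(C)[Si](C)(C)Oc1ccc(cc1)-c1oc2c(O[Si](C)(C)C(C)(C)C)c(O[Si](C)(C)C(C)(C)C)ccc2c(=O)c1O[Si](C)(C)C(C)(C)C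
F4 | step 6 | (2R,3R,4R)-3,7,8-tris[(tert-butyldimethylsilyl)oxy]-2-{4-[(tert-butyldimethylsilyl)oxy]phenyl}-3,4-dihydro-2H-chromen-4-ol | CC(C)(C)[Si](C)(C)Oc1ccc(cc1)[C@H]1Oc2c(ccc(O[Si](C)(C)C(C)(C)C)c2O[Si](C)(C)C(C)(C)C)[C@@H](O)[C@H]1O[Si](C)(C)C(C)(C)C
F5 | step 7 | (2R,3S,4S)-4-(benzylsulfanyl)-2-(4-hydroxyphenyl)-3,4-dihydro-2H-chromene-3,7,8-triol (2,3-cis-3,4-trans) | c1ccccc1CS[C@H]1c2ccc(O)c(O)c2O[C@H](c2ccc(O)cc2)[C@@H]1O
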